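The reading to start from is the last one of the ash run, at 8.00 min.

| setting | ash | cedar | epsilon | beta |
|---|---|---|---|---|
| starting complex | 20 mM | 20 mM | 20 mM | 20 mM |
| incoming ligand | 2 equiv | 3.3 equiv | 2.20 equiv | 1.50 equiv |
| remark | run made earlier | run made earlier |  |  |
| time |  |  | 15 min | 15 min |

| run | time / min | starting complex / % | complex with two exchanged / % |
|---|---|---|---|
| ash | 1.00 | 80 | 0 |
| ash | 2.50 | 64 | 3 |
| ash | 5.00 | 40 | 0 |
| ash | 8.00 | 29 | 4 |
| cedar | 2.00 | 56 | 0 |
| cedar | 4.00 | 31 | 5 |
| cedar | 6.00 | 19 | 0 |
| cedar | 8.00 | 9 | 1 |

(each reading ± 2 percentage points)

- part of the starting complex that has reacted at the end, epsilon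
- part of the starting complex that has reacted at the end, beta
- what raising the equivalents of incoming ligand from its lowest to its highest value here does to the part of the starting complex that has reacted (changes below 5 percentage points count as none) (it falls / no change / it rises)

- what was read earlier has a scatter of 2 percentage points, one standard deviation
- what has gone from starting complex into another species counts as reacted, even if it can come back

**What do the runs show?** The starting complex decays, and it goes further with more incoming ligand. At 8.00 min, cedar stands at 9% and ash at 29%.

**What one number carries that?** Go to logarithms. Ash lost 0.538 decades of starting complex in 8.00 min at 2 equiv. So the decade rate d, the decades of starting complex lost per minute at the equivalents of ash, is 0.0672 min⁻¹. This is a pseudo-first-order view: the ligand is taken as held at its charge, d scales with the equivalents, and the time constant shortens in proportion.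

**Cedar, scaled to the equivalents of ash, gives 0.0792 min⁻¹. Why not use that?** Ash lies nearer the flasks asked about. Also, one scatter moves a small reading further in decades than a large one.

**Your reckoning, then?** Epsilon gets 1.11 decades, so 92.2% has reacted. Beta gets 0.756 decades, so 82.5% has reacted. The gap is 9.8 percentage points against a margin of 5 points, so the part reacted rises.

**But the ligand is consumed. Doesn't that break d?** It bends it. Beta has less ligand to spare than epsilon, so I read my beta figure as the high side.

The forecast says 90% for epsilon and 77% for beta, and that it rises. Its grounds: “This points to an associative step, first order in each partner”. Both its numbers stand below mine.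

The flask gives 88.3% for epsilon and 79.6% for beta, so it rises, by 8.7 points. The main reason for that gap is the difference in equivalents of incoming ligand. The forecast held.

    starting complex + incoming ligand → leaving ligand + complex with one exchanged (k = 0.0420 L mol⁻¹ s⁻¹)
    complex with one exchanged + incoming ligand → leaving ligand + complex with two exchanged (k = 0.00430 L mol⁻¹ s⁻¹)
    leaving ligand + starting complex ⇌ idle adduct, settled at all times (K = 780 L mol⁻¹)
    complex with two exchanged + incoming ligand → leaving ligand + complex with three exchanged (k = 0.0490 L mol⁻¹ s⁻¹)

In beta, d promised 0.756 decades, and the flask lost 0.690. The depletion of incoming ligand, which ends at 68.7% of its charge, is a part of what beta lacks: with the ligand held at charge, beta reaches 84.8% rather than 79.6%. Now take a neighbour like beta but with 0.900 equiv. There d gives 0.454 decades, so 64.8% reacted; the computed flask gives 62.4%.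

(The runs are calculated from invented constants; scatter was added.)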